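The earlier runs and the new flask were generated by integration for an exercise.

A factor of 2.92 in target at 1.8 min, Friday's flask over Monday's, for 3.00 times the catalyst, told me that the opening rate goes nearly in step with c(catalyst). The flasks, readings and questions are these:

| flask | substrate | partner | catalyst | time |
|---|---|---|---|---|
| Monday's | 0.100 M | 0.150 M | 0.00500 M |  |
| Friday's | 0.100 M | 0.150 M | 0.0150 M |  |
| Tuesday's | 0.100 M | 0.220 M | 0.00500 M |  |
| Saturday's | 0.150 M | 0.150 M | 0.00500 M |  |
| Sunday's | 0.0330 M | 0.0500 M | 0.00500 M | 45 min |

- Monday's run (time / min: [target] / M): 1.8: 0.0052; 4.0: 0.0117; 9.0: 0.0236; 20: 0.0435; 45: 0.0603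
- Friday's run (time / min: [target] / M): 1.8: 0.0152; 4.0: 0.0312; 9.0: 0.0559; 20: 0.0800; 45: 0.0866
- Tuesday's run (time / min: [target] / M): 1.8: 0.0055; 4.0: 0.0121; 9.0: 0.0239; 20: 0.0444; 45: 0.0635
- Saturday's run (time / min: [target] / M): 1.8: 0.0081; 4.0: 0.0170; 9.0: 0.0351; 20: 0.0609; 45: 0.0726

(each reading ± 3 × 10⁻⁴ M)

- Overall: substrate + partner -> target, with catalyst as catalyst.
- Constant volume, constant temperature.
- Readings of a species count what is bound in complexes too.
- "The second partner" is partner.
- An order is taken over about fifteen percent of the charge, up and down.

- how the opening rate goes with [partner] round the charge of the Monday's run: the exponent of the rate at two percent of substrate gone to target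
- how the opening rate goes with [substrate] round the charge of the Monday's run: the exponent of the rate at two percent of substrate gone to target (one fixed amount of target, the same in the runs compared)
- target in the Sunday's run at 45 min, as a share of the substrate charged
- which of these the readings show (the second partner is lost in pairs / nothing beyond the main steps / the catalyst rests as a dimer / the product speeds the reaction / the substrate pairs with itself / the product kills the catalyst)

At 4.0 min, Saturday's flask held 1.45 times Monday's target for 1.50 times the substrate. Tuesday's flask held 1.03 times Monday's target for 1.47 times the partner, a rise far less than the rise in charge. So I took the opening rate as c(catalyst) times c(substrate), and I read the capture of substrate by catalyst as the rate-limiting step, with the partner's step fast behind it. Each flask then starts pseudo-first-order in substrate. Monday's reading at 4.0 min gives 0.0311 min⁻¹, which I call the clock constant: the first-order constant of substrate loss at Monday's catalyst charge, scaled for another flask by its c(catalyst). A flask's clock is its scaled constant times the time.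

Sunday's flask has Monday's catalyst charge, so its clock at 45 min reads 1.40, and a clock running in full gives 75.3 % of the substrate as target. That was my weak link, because Monday's flask has the same clock at 45 min yet stood at 60.3 %, less than that. Its readings used a share of 0.660 of its clock. Sunday's charges of substrate and partner are each a third of Monday's. If the wear goes with those concentrations, Sunday's flask should land between the two figures, so I committed to the middle, 67.8 %.

The forecast gave 0.08 for the partner order, 0.97 for the substrate order and 64 % for Sunday's flask, within 55 % to 70 %. My figure lies above its value. On the last question it chose this: the product kills the catalyst, saying “The stall tracks product build-up”.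

Sunday's flask gave 65.9 %, with orders of 0.077 in partner and 0.98 in substrate. On the last question the forecast parts from the flask, whose readings show this: the second partner is lost in pairs.

    catalyst + substrate ⇌ catalyst-substrate complex (7.080 M⁻¹ min⁻¹, 0.6480 min⁻¹)
    catalyst-substrate complex + partner → target + catalyst (113.4 M⁻¹ min⁻¹)
    2 partner → lost reagent (0.4878 M⁻¹ min⁻¹)

Sunday's flask thus used a share of 0.769 of its clock, more than Monday's 0.660. Scaled to Friday's catalyst, the clock constant puts half of the substrate charged as target at 7.43 min, and Friday's flask reached it at 7.58 min.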